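**Retrosynthetic overview**
1. Prismatomerin 9 ⇒ α-methylene spirolactone 7 + 4-iodophenol 8. The C13–aryl bond is made last by a Heck reaction, so no protecting groups are needed.
2. 7 ⇒ acrylic acid 6. A light-driven Cu(II)-carboxylate dehydrogenative 5-exo spirolactonisation forms the C8–O bond and the C6=C7 alkene (key step).
3. 6 ⇒ Meldrum's acid adduct 4 ⇒ 10-oxogenipin 2 + Meldrum's acid 3. A Knoevenagel / hemiacetal oxa-Michael domino forms C10–C11 and C10–O–C1.
4. 2 ⇒ genipin 1, which supplies C5, C9, the cyclopenta[c]pyran and the ester.
5. Ring order: cyclopenta[c]pyran (bought) → bridging acetal oxolane (step 2) → spiro-γ-lactone (step 4).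

Assumption: iridoid numbering is used. C1 is the acetal CH, C3=C4 the enol ether, C5/C9 the ring-fusion CH, C8 the spiro carbon and C10 the O–CH. C11, C12 and C13 are the lactone α-carbon, the C=O and the exocyclic CH. Genipin (from Gardenia fruit) is taken as a bulk commercial chiral-pool material.

**Step 1**
Reactants: 1 genipin
Product: 2 10-oxogenipin (C10 enal; C1 lactol, C5 and C9 unchanged)
Conditions: activated MnO2 (15 equiv), CH2Cl2/EtOAc, rt, 2–4 h
Reagents that add atoms: none
Why: Heterogeneous MnO2 allylic oxidation takes only the primary allylic alcohol, leaves the non-allylic lactol, the enol ether and the ester intact, and touches no stereocentre.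

**Step 2**
Reactants: 2 10-oxogenipin; 3 Meldrum's acid
Product: 4 (1R,5S,9S,10S)-10-(2,2-dimethyl-4,6-dioxo-1,3-dioxan-5-yl)-1,10-anhydrogenipin. It is a tricyclic acetal with O bridging C1 and C10. The Meldrum's ring is exo (syn to H-1 and H-9) and C7=C8 is retained.
Conditions: 3 (1.05 equiv), pyridine/CH2Cl2 1:4, 4 Å MS, 0 °C → rt; cold aq NaHSO4 work-up; used crude
Reagents that add atoms: Meldrum's acid, CC1(C)OC(=O)CC(=O)O1
Why: In this domino Knoevenagel condensation / hemiacetal oxa-Michael addition (Evans–Prunet type, 5-exo-trig), the lactol anomerises by ring–chain tautomerism, only the α-OH can reach C10, and because the addition to the very electrophilic alkylidene Meldrum's acid is reversible the large group settles on the convex exo face, giving 10S with C1 locked as R by the bridge.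

**Step 3**
Reactants: 4; 5 Eschenmoser's salt
Product: 6 2-[(1R,5S,9S,10R)-1,10-anhydrogenipin-10-yl]acrylic acid (exo 1-carboxyvinyl group on C10)
Conditions: 5 (1.5 equiv), THF, rt, 1 h; then H2O (THF/H2O 4:1), 60 °C
Reagents that add atoms: Eschenmoser's salt, C[N+](C)=C.[I-] (gives the =CH2 carbon); water, O (may supply a carboxyl O)
Why: This is the standard Meldrum's acid → α-substituted acrylate methylenation (Mannich alkylation, hydrolytic ring opening, then decarboxylative Grob-type loss of Me2NH, CO2 and acetone), and C-alkylation makes C11 quaternary, which blocks retro-Michael and preserves C10.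

**Step 4 (key step)**
Reactants: 6
Product: 7 methyl (1S,4S,8R,10S,14S)-11-methylidene-12-oxo-7,9,13-trioxatetracyclo[6.5.1.0^1,10.0^4,14]tetradeca-2,5-diene-5-carboxylate (the target skeleton with =CH2 in place of the benzylidene)
Conditions: Cu(OTf)2 (2.5 equiv), Li2CO3 (3 equiv), MeCN (0.02 M), 390 nm LEDs, 25–30 °C, Ar
Reagents that add atoms: none
Why: Proposed new method: Cu(II)-carboxylate LMCT dehydrogenative spirolactonisation, in which 390 nm excitation of the Cu(II) carboxylate of 6 gives Cu(I) and an acryloyloxy radical that loses CO2 only slowly because its carboxyl sits on an sp2 carbon (as with aroyloxy radicals); the exo C10 tether holds this O-radical directly over the β-face of C8, so it closes 5-exo-trig (C7 is out of reach, C7–C8–C10–C11 dihedral about 100°) to form the C8–O bond and the 8S quaternary centre under substrate control; a second Cu(II) traps the C7 radical and Kochi-type β-H elimination can use only C6–H because C8 is quaternary, giving C6=C7; no electrophile has to enter the concave face, unlike halo- or seleno-lactonisation; the closest known reaction types are Cu-LMCT decarboxylative functionalisation of benzoic acids, Cu(II) oxidative elimination of alkyl radicals, Kharasch–Sosnovsky allylic acyloxylation and photo-aerobic Se-catalysed dehydrogenative lactonisation.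

**Step 5**
Reactants: 7; 8 4-iodophenol
Product: 9 prismatomerin
Conditions: 8 (1.5 equiv), Pd(OAc)2 (10 mol %), n-Bu4NCl (1 equiv), NaHCO3 (2.5 equiv), DMF, 60 °C, Ar
Reagents that add atoms: 4-iodophenol, Oc1ccc(I)cc1
Why: In this ligand-free (Jeffery) Mizoroki–Heck arylation of an α-methylene-γ-butyrolactone, the aryl group adds to the terminal CH2 and syn β-H elimination from the benzylic carbon gives the exocyclic E-benzylidene (aryl anti to C=O), while the free phenol is tolerated, C6=C7 and C3=C4 are far less reactive, and no stereocentre is touched.

**Compound list**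

| No. | Name | SMILES | Role |
|---|---|---|---|
| 1 | genipin | COC(=O)C1=CO[C@H]([C@H]2[C@@H]1CC=C2CO)O | starting material |
| 2 | 10-oxogenipin | COC(=O)C1=CO[C@H]([C@H]2[C@@H]1CC=C2C=O)O | intermediate |
| 3 | Meldrum's acid | CC1(C)OC(=O)CC(=O)O1 | starting material |
| 4 | exo-10-(Meldrum's acid-5-yl)-1,10-anhydrogenipin | COC(=O)C1=CO[C@@H]2O[C@@H](C4C(=O)OC(C)(C)OC4=O)C3=CC[C@H]1[C@H]23 | intermediate |
| 5 | Eschenmoser's salt | C[N+](C)=C.[I-] | starting material |
| 6 | exo-10-(1-carboxyvinyl)-1,10-anhydrogenipin | COC(=O)C1=CO[C@@H]2O[C@@H](C(=C)C(O)=O)C3=CC[C@H]1[C@H]23 | intermediate |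
| 7 | α-methylene spirolactone (desaryl prismatomerin) | COC(=O)C1=CO[C@@H]2O[C@H]3C(=C)C(=O)O[C@]34C=C[C@H]1[C@H]24 | intermediate |
| 8 | 4-iodophenol | Oc1ccc(I)cc1 | starting material |
| 9 | prismatomerin | COC(=O)C1=CO[C@@H]2O[C@H]3/C(=C\c4ccc(O)cc4)C(=O)O[C@]34C=C[C@H]1[C@H]24 | target |

**Step count:** 5 steps in total. The longest linear sequence is 5 steps (1 → 2 → 4 → 6 → 7 → 9).

**Steps most likely to fail**
1. **Step 4 (proposed new reaction).**
   - Risks: decarboxylation to a vinyl radical; over-oxidation of the C7 radical to a cation, leading to Ritter capture by MeCN; acetal cleavage by the Lewis-acidic copper salts.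
   - Fallback (known chemistry): Schenck ene reaction of 6 (O2, TPP, visible light, CH2Cl2, 0 °C). Singlet oxygen attacks the convex face, where only H-6β is usable. Abstracting H-9 would place an alkene at the central bowl carbon, and H-10 lies in the alkene plane. The product is the C8 tertiary allylic hydroperoxide. PPh3 reduction and EDC/DMAP lactonisation then give 7 (+1–2 steps).
2. **Step 2.**
   - Risks: competing condensation at the ring-opened C1 aldehyde; retro-oxa-Michael of neutral 4 during isolation.
   - Fallback: switch to carbonyl addition. Convert 1 to its 1-O-methyl acetal (MeOH, CSA) and oxidise with MnO2. Carry out vinylalumination of the enal (tert-butyl propiolate, DIBAL-H/NMO). Treat with TFA, which closes the C1–O–C10 acetal and cleaves the t-Bu ester, giving 6 after the C10 epimers are separated (+1 step, weaker C10 control).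
3. **Step 5.**
   - Risks: Pd(0) ionisation of the tertiary allylic lactone; β-H elimination toward C10–H, giving an endocyclic butenolide.
   - Fallback: arylate before the lactone exists. Carry out the Heck reaction on acid 6 with 4-iodophenyl acetate to give the (E)-α-substituted 4-acetoxycinnamic acid. Apply the step-4 lactonisation, then deacetylate with NH4OAc in aq MeOH (+1 step).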